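**Retrosynthetic overview**

1. The strategy rests on the cis-fused α-methylene-γ-lactone ring (C1, C2, O, C16, C15, with exocyclic C15=C17). Its carbonyl C16 lies between vinyl carbon C15 and the oxygen on C2, so C16 is brought in last as CO between a C15 enol triflate and the free C2 hydroxyl of the finished 14-membered carbocycle (C1–C14).
2. The enol triflate comes from the C15 methyl ketone 34 by kinetic enolisation; the carbocycle is closed at C10–C11 by an intramolecular allyl–vinyl Stille coupling of 33.
3. C1–C2 and both stereocentres come from an Evans syn-aldol of the west imide 23 (C11–C15; prenyl bromide, acetic acid, (R)-4-benzyl-2-oxazolidinone) with the east α-alkoxy aldehyde 14 (C2–C10).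
4. Aldehyde 14 comes from (S)-citronellal (C2–C9, C4 centre): O3 by proline α-aminoxylation, the C8 carbinol by Sharpless epoxidation and hydride opening, C10 by Ohira–Bestmann homologation.
5. Ring order: 14-membered carbocycle (step 23), lactone (step 26), epoxide (step 29, after O3 deprotection and acetylation).

Key step: step 26

Remark: cembrane numbering is used throughout (ring C1–C14, lactone arm C15(=C17)–C16). O3 is carried through the key step as its 4-methoxybenzyl (PMB) ether so that only O2 can close the lactone, so the key precursor 37 and key product 39 are the O3-PMB forms of the free alcohols. TES = triethylsilyl.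

**Route**

Step 1
Reactants: 1 (S)-citronellal
Product: 3 (2R,3S)-2-(anilinooxy)-3,7-dimethyloct-6-en-1-ol, via α-anilinooxy aldehyde 2 (not isolated)
Conditions: PhNO, L-proline (20 mol%), DMSO, rt; then NaBH4, EtOH, 0 °C
Reagents that add atoms: nitrosobenzene O=Nc1ccccc1
Why: Organocatalytic α-aminoxylation through the proline enamine puts the nitroso oxygen on one enamine face under catalyst control, so L-proline should set the new 2R centre (C3 of the target) regardless of the neighbouring 3S methyl centre, and reduction in the same flask removes the epimerisable aldehyde.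

Step 2
Reactants: 3 (2R,3S)-2-(anilinooxy)-3,7-dimethyloct-6-en-1-ol
Product: 4 (2R,3S)-3,7-dimethyloct-6-ene-1,2-diol
Conditions: Zn, AcOH, EtOH, rt
Reagents that add atoms: none
Why: Reductive N–O cleavage by zinc in acetic acid frees the secondary hydroxyl without touching the trisubstituted alkene or either stereocentre.

Step 3
Reactants: 4 (2R,3S)-3,7-dimethyloct-6-ene-1,2-diol
Product: 5 (4R)-2-(4-methoxyphenyl)-4-[(2S)-6-methylhept-5-en-2-yl]-1,3-dioxolane (both epimers at the acetal carbon)
Conditions: 4-MeOC6H4CH(OMe)2, pyridinium p-toluenesulfonate (cat.), CH2Cl2, rt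
Reagents that add atoms: 4-methoxybenzaldehyde dimethyl acetal COC(OC)c1ccc(OC)cc1
Why: Acid-catalysed transacetalisation ties both hydroxyls into a 4-methoxybenzylidene acetal that is later opened to leave O3 as a PMB ether; the acetal carbon forms as an epimer mixture, which does not matter because that centre is destroyed in step 10.

Step 4
Reactants: 5 4-methoxybenzylidene acetal
Product: 6 (2E,6S)-6-[(4R)-2-(4-methoxyphenyl)-1,3-dioxolan-4-yl]-2-methylhept-2-en-1-ol
Conditions: SeO2 (cat.), t-BuOOH, CH2Cl2, rt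
Reagents that add atoms: selenium dioxide O=[Se]=O; tert-butyl hydroperoxide CC(C)(C)OO
Why: Allylic oxidation by SeO2 (ene reaction, then [2,3]-sigmatropic shift) attacks the gem-dimethyl end of the trisubstituted alkene at the methyl group trans to the chain, so the E allylic alcohol should form.

Step 5
Reactants: 6 E allylic alcohol
Product: 7 [(2R,3R)-3-{(3S)-3-[(4R)-2-(4-methoxyphenyl)-1,3-dioxolan-4-yl]butyl}-2-methyloxiran-2-yl]methanol
Conditions: Ti(OiPr)4 (10 mol%), D-(−)-diethyl tartrate (12 mol%), t-BuOOH, 4 Å molecular sieves, CH2Cl2, −20 °C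
Reagents that add atoms: tert-butyl hydroperoxide CC(C)(C)OO
Why: Sharpless asymmetric epoxidation of the E 2-methyl allylic alcohol with the D-(−)-tartrate ligand delivers oxygen to the face that gives the (2R,3R)-epoxide, which fixes the quaternary carbon that becomes C8 under reagent control.

Step 6
Reactants: 7 epoxy alcohol
Product: 8 (2S,6S)-6-[(4R)-2-(4-methoxyphenyl)-1,3-dioxolan-4-yl]-2-methylheptane-1,2-diol
Conditions: LiAlH4, THF, 0 °C to rt
Reagents that add atoms: none
Why: Hydride opens the epoxide in an SN2 reaction at the less hindered secondary carbon (C7), so the C8–O bond and its configuration are kept and the tertiary alcohol of the target appears; the acetal is inert to LiAlH4.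

Step 7
Reactants: 8 1,2-diol
Product: 9 (2S,6S)-6-[(4R)-2-(4-methoxyphenyl)-1,3-dioxolan-4-yl]-2-methyl-1,2-bis(triethylsilyloxy)heptane
Conditions: Et3SiOTf, 2,6-lutidine, CH2Cl2, −78 to 0 °C
Reagents that add atoms: triethylsilyl trifluoromethanesulfonate CC[Si](CC)(CC)OS(=O)(=O)C(F)(F)F
Why: Silylation with the silyl triflate and a hindered base is reactive enough to cap the tertiary as well as the primary hydroxyl, while the excess lutidine keeps the acetal intact.

Step 8
Reactants: 9 bis(triethylsilyl) ether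
Product: 11 (2S,6S)-6-[(4R)-2-(4-methoxyphenyl)-1,3-dioxolan-4-yl]-2-methyl-2-(triethylsilyloxy)heptanal, via alkoxysulfonium chloride 10 (not isolated)
Conditions: (COCl)2, Me2SO, CH2Cl2, −78 to −40 °C; then Et3N, −78 to 0 °C
Reagents that add atoms: none
Why: Under Swern conditions the chlorosulfonium reagent cleaves the unhindered primary silyl ether (the tertiary one is too hindered) and oxidises that oxygen through the alkoxysulfonium ylide, so the aldehyde forms without a free α-hydroxy aldehyde ever being present.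

Step 9
Reactants: 11 α-silyloxy aldehyde
Product: 12 (4R)-2-(4-methoxyphenyl)-4-[(2S,6S)-6-methyl-6-(triethylsilyloxy)oct-7-yn-2-yl]-1,3-dioxolane
Conditions: dimethyl (1-diazo-2-oxopropyl)phosphonate, K2CO3, MeOH, 0 °C to rt
Reagents that add atoms: dimethyl (1-diazo-2-oxopropyl)phosphonate COP(=O)(OC)C(=[N+]=[N-])C(C)=O
Why: Seyferth–Gilbert homologation with the Ohira–Bestmann reagent turns the aldehyde into the terminal alkyne (C9≡C10), and the aldehyde has no α-hydrogen, so the basic methanol cannot epimerise C8.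

Step 10
Reactants: 12 alkyne acetal
Product: 13 (2R,3S,7S)-2-(4-methoxybenzyloxy)-3,7-dimethyl-7-(triethylsilyloxy)non-8-yn-1-ol
Conditions: iBu2AlH, CH2Cl2, −78 to 0 °C
Reagents that add atoms: none
Why: Reductive opening of the 4-methoxybenzylidene acetal by iBu2AlH is regioselective because aluminium binds the less hindered primary oxygen and hydride is delivered to the oxocarbenium ion, which leaves the PMB group on the secondary oxygen (O3) and frees the primary alcohol.

Step 11
Reactants: 13 primary alcohol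
Product: 14 (2R,3S,7S)-2-(4-methoxybenzyloxy)-3,7-dimethyl-7-(triethylsilyloxy)non-8-ynal (east fragment, C2–C10)
Conditions: Dess–Martin periodinane, CH2Cl2, 0 °C to rt
Reagents that add atoms: none
Why: Dess–Martin oxidation is mild and nearly neutral, so the α-alkoxy aldehyde should form without epimerisation at C3 and is used at once.

Step 12
Reactants: 15 prenyl bromide; 16 acetic acid
Product: 18 5-methylhex-4-enoic acid, via dilithium acetate 17 (not isolated)
Conditions: LiN(iPr)2 (2.1 equiv), THF/DMPU, 0 °C; then 15, 0 °C to rt; HCl work-up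
Reagents that add atoms: none
Why: Alkylation of the carboxylic acid dianion at carbon with the reactive primary allylic bromide (SN2) gives the C1/C15 two-carbon unit joined to C14–C12.

Step 13
Reactants: 18 5-methylhex-4-enoic acid; 19 (R)-4-benzyl-2-oxazolidinone
Product: 21 (R)-4-benzyl-3-(5-methylhex-4-enoyl)oxazolidin-2-one, via mixed pivalic anhydride 20 (not isolated)
Conditions: t-BuCOCl, Et3N, THF, −20 °C; then 19, LiCl, −20 °C to rt
Reagents that add atoms: none
Why: N-acylation of the oxazolidinone by the mixed anhydride takes place at the less hindered acyl carbon and installs the Evans auxiliary.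

Step 14
Reactants: 21 imide
Product: 22 (R)-4-benzyl-3-[(E)-6-hydroxy-5-methylhex-4-enoyl]oxazolidin-2-one
Conditions: SeO2 (cat.), t-BuOOH, CH2Cl2, rt
Reagents that add atoms: selenium dioxide O=[Se]=O; tert-butyl hydroperoxide CC(C)(C)OO
Why: SeO2 allylic oxidation hydroxylates the methyl group trans to the chain on the more substituted alkene carbon, which gives the E C12=C13 alkene with C11 as CH2OH.

Step 15
Reactants: 22 allylic alcohol
Product: 23 (R)-4-benzyl-3-[(E)-5-methyl-6-(triethylsilyloxy)hex-4-enoyl]oxazolidin-2-one (west fragment)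
Conditions: Et3SiCl, imidazole, CH2Cl2, 0 °C
Reagents that add atoms: chlorotriethylsilane CC[Si](CC)(CC)Cl
Why: Silylation of the primary allylic alcohol protects O11 for the enolisation in step 16 with a group that is later removed more easily than any other silyl ether in the molecule.

Step 16
Reactants: 23 west imide; 14 east aldehyde
Product: 26 Evans aldol adduct (1R,2R,3R,4S,8S): (4R)-4-benzyl-3-acyl-oxazolidin-2-one with acyl chain C15(=O)–C1H[CH2CH=C(CH3)CH2OTES]–C2H(OH)–C3H(OPMB)–C4H(CH3)–(CH2)3–C8(CH3)(OTES)–C≡CH, via boron enolate 24 (not isolated), via boron aldolate 25 (not isolated)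
Conditions: 23, Bu2BOTf, iPr2NEt, CH2Cl2, −78 to 0 °C; then 14, −78 to −10 °C; pH 7 buffer, MeOH, H2O2, 0 °C
Reagents that add atoms: none
Why: In this Evans syn-aldol the Z dibutylboron enolate reacts through a Zimmerman–Traxler chair in which the (R)-benzyl auxiliary shields one enolate face, which sets C1 (R) and C2 (R) syn to each other, and this reagent control is expected to override the weaker Cornforth preference of the α-alkoxy aldehyde for the C2/C3-anti isomer.

Step 17
Reactants: 26 aldol adduct
Product: 27 Weinreb amide (1R,2R,3R,4S,8S) with free C2 hydroxyl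
Conditions: MeNHOMe·HCl, AlMe3, CH2Cl2, −20 to 0 °C
Reagents that add atoms: N,O-dimethylhydroxylamine hydrochloride CNOC.Cl
Why: Transamidation with the aluminium amide attacks the exocyclic imide carbonyl, helped by the aluminium alkoxide of the free β-hydroxyl, and releases the auxiliary without epimerising C1.

Step 18
Reactants: 27 Weinreb amide
Product: 28 O2-triethylsilyl Weinreb amide
Conditions: Et3SiOTf, 2,6-lutidine, CH2Cl2, −78 °C
Reagents that add atoms: triethylsilyl trifluoromethanesulfonate CC[Si](CC)(CC)OS(=O)(=O)C(F)(F)F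
Why: Silylation of the secondary hydroxyl protects O2 through the organometallic and enolate steps and blocks retro-aldol cleavage.

Step 19
Reactants: 28 silylated Weinreb amide
Product: 29 methyl ketone (1R,2R,3R,4S,8S): CH3C15(=O)–C1H[CH2CH=C(CH3)CH2OTES]–C2H(OTES)–C3H(OPMB)–C4H(CH3)–(CH2)3–C8(CH3)(OTES)–C≡CH
Conditions: MeMgBr (excess), THF, −20 to 0 °C; NH4Cl work-up
Reagents that add atoms: methylmagnesium bromide C[Mg]Br
Why: In this Weinreb ketone synthesis the chelated tetrahedral adduct survives until work-up, so addition stops at the methyl ketone (C17 introduced), and the excess reagent covers the acidic alkyne hydrogen, which returns on quenching.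

Step 20
Reactants: 29 methyl ketone
Product: 30 C11 allylic alcohol (alkyne retained; O2 and O8 still silylated)
Conditions: pyridinium p-toluenesulfonate, MeOH/CH2Cl2, 0 °C
Reagents that add atoms: none
Why: Acid-catalysed methanolysis removes the unhindered primary allylic silyl ether much faster than the hindered secondary (O2) and tertiary (O8) ones, so only O11 is freed.

Step 21
Reactants: 30 alkyne allylic alcohol
Product: 31 (9E)-C10-tributylstannyl alkene (vinylstannane) with free C11 hydroxyl
Conditions: Bu3SnH, PdCl2(PPh3)2 (3 mol%), THF, 0 °C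
Reagents that add atoms: tributyltin hydride CCCC[SnH](CCCC)CCCC
Why: Palladium-catalysed hydrostannation adds H and Sn syn across the terminal alkyne with tin at the terminal carbon, away from the bulky quaternary C8, and so gives the E C9=C10 vinylstannane.

Step 22
Reactants: 31 vinylstannane allylic alcohol
Product: 33 C11 allylic chloride bearing the C10 vinylstannane, via allylic mesylate 32 (not isolated)
Conditions: MsCl, 2,4,6-collidine, LiCl, DMF, 0 °C
Reagents that add atoms: lithium chloride [Li+].[Cl-]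
Why: Mesylation followed by SN2 displacement with chloride converts the primary allylic alcohol to the chloride without allylic transposition or loss of the E geometry, under non-acidic conditions that the vinylstannane tolerates.

Step 23
Reactants: 33 allylic chloride vinylstannane
Product: 34 macrocyclic methyl ketone: (1R,2R,3R,4S,8S,9E,12E)-1-acetyl-3-(4-methoxybenzyloxy)-4,8,12-trimethyl-2,8-bis(triethylsilyloxy)cyclotetradeca-9,12-diene (cembrane locants)
Conditions: Pd2(dba)3 (10 mol%), AsPh3 (40 mol%), THF, 60 °C, 1 mM, slow addition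
Reagents that add atoms: none
Why: In this intramolecular Stille coupling, zerovalent palladium ionises the allylic chloride to a π-allyl complex, the vinylstannane transmetalates and reductive elimination at the less substituted allyl terminus forms C10–C11, which closes the 14-membered ring as the skipped 9E,12E-diene; high dilution favours ring closure over oligomerisation.

Step 24
Reactants: 34 macrocyclic methyl ketone
Product: 36 C15 enol triflate with O2 and O8 silylated, via potassium enolate 35 (not isolated)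
Conditions: KN(SiMe3)2, THF, −78 °C; then PhNTf2, −78 to −20 °C
Reagents that add atoms: N-phenylbis(trifluoromethanesulfonimide) O=S(=O)(N(c1ccccc1)S(=O)(=O)C(F)(F)F)C(F)(F)F
Why: Kinetic deprotonation by the bulky amide base occurs at the unhindered methyl group (C17) and not at the tertiary C1–H, and O-triflation of that enolate gives the 1,1-disubstituted enol triflate while C1 stays untouched.

Step 25
Reactants: 36 bis-silylated enol triflate
Product: 37 key precursor: (1R,2R,3R,4S,8S,9E,12E)-3-(4-methoxybenzyloxy)-4,8,12-trimethyl-1-[1-(trifluoromethylsulfonyloxy)vinyl]cyclotetradeca-9,12-diene-2,8-diol (cembrane locants)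
Conditions: HF·pyridine, pyridine, THF, 0 °C to rt
Reagents that add atoms: none
Why: Buffered fluoride desilylation removes both triethylsilyl ethers, the alkenyl triflate and the PMB ether are stable to it, and only O2 is then placed to close a lactone.

Step 26
Reactants: 37 enol triflate diol; 38 carbon monoxide
Product: 39 (1S,2R,3R,4S,8S)-8-hydroxy-3-(4-methoxybenzyloxy)cembra-9E,12E,15(17)-trien-16,2-olide
Conditions: Pd(PPh3)4 (10 mol%), CO (1 atm), Bu3N, LiCl, MeCN, 65 °C
Reagents that add atoms: carbon monoxide [C-]#[O+] (compound 38)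
Why: Zerovalent palladium adds oxidatively into the C15–OTf bond of 37 (LiCl turns the alkenylpalladium triflate into the chloride), CO inserts to give the acryloylpalladium species, the C2 hydroxyl attacks the acyl carbon and Bu3N takes up the acid, which releases the lactone and returns zerovalent palladium. The closest known reaction type is the palladium-catalysed carbonylative lactonization of hydroxy alkenyl triflates and halides to butenolides and α-methylene lactones. The one ring closed, the lactone (C1, C15, C16, O, C2), forms by 5-exo-trig closure at the acyl carbon with the new bonds C15–C16 and C16–O2. No stereocenter is created: C1 and C2 keep the syn relation set by the aldol of step 16 because neither the C1–C15 nor the C2–O bond is broken, so the lactone is cis-fused (the change of the C1 descriptor from R to S is a priority change only). The step needs the acyl group to be taken by O2 alone, and the substrate secures this: O3 is blocked as its PMB ether (no six-membered lactone), the tertiary C8 hydroxyl could only close a strained 11-membered bridge, and the other alkenes are unactivated. The base-sensitive acrylate thus appears only after every enolate and organometallic step is over.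

Step 27
Reactants: 39 O3-PMB lactone
Product: 40 (1S,2R,3R,4S,8S)-3,8-dihydroxycembra-9E,12E,15(17)-trien-16,2-olide
Conditions: DDQ, CH2Cl2/pH 7 buffer, 0 °C
Reagents that add atoms: none
Why: Oxidative cleavage of the electron-rich PMB ether by DDQ in wet solvent frees O3 under neutral conditions that leave the methylene lactone, the skipped diene and the tertiary allylic alcohol alone.

Step 28
Reactants: 40 diol lactone
Product: 41 (1S,2R,3R,4S,8S)-3-acetoxy-8-hydroxycembra-9E,12E,15(17)-trien-16,2-olide
Conditions: Ac2O, pyridine, DMAP (cat.), CH2Cl2, 0 °C to rt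
Reagents that add atoms: acetic anhydride CC(=O)OC(C)=O
Why: DMAP-catalysed acylation takes the secondary C3 hydroxyl, while the tertiary C8 hydroxyl is too hindered to react under these conditions.

Step 29
Reactants: 41 12,13-deoxy acetate
Product: 42 target, (1S,2R,3R,4S,8S,12R,13R)-3-acetoxy-12,13-epoxy-8-hydroxycembra-9E,15(17)-dien-16,2-olide (CNP0202356.4)
Conditions: 1,2:4,5-di-O-isopropylidene-β-D-erythro-2,3-hexodiulo-2,6-pyranose (30 mol%), KHSO5 (as 2KHSO5·KHSO4·K2SO4), K2CO3, Bu4NHSO4, MeCN/CH2(OMe)2/aq. Na2B4O7–Na2EDTA buffer, 0 °C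
Reagents that add atoms: potassium peroxymonosulfate [K+].[O-]S(=O)(=O)OO
Why: In this Shi epoxidation the chiral dioxirane from the D-fructose-derived ketone transfers oxygen through a spiro transition state to the more electron-rich trisubstituted E C12=C13 alkene, on the face that gives the (12R,13R)-epoxide by catalyst control, while the electron-poor C15=C17 and the less substituted, hindered C9=C10 should react more slowly.

**Compound list**

1 | (S)-citronellal | C[C@@H](CCC=C(C)C)CC=O | starting material
2 | (2R,3S)-2-(anilinooxy)-3,7-dimethyloct-6-enal (formed in the flask) | O=C[C@H](ONc1ccccc1)[C@@H](C)CCC=C(C)C | intermediate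
3 | (2R,3S)-2-(anilinooxy)-3,7-dimethyloct-6-en-1-ol | OC[C@H](ONc1ccccc1)[C@@H](C)CCC=C(C)C | intermediate
4 | (2R,3S)-3,7-dimethyloct-6-ene-1,2-diol | OC[C@H](O)[C@@H](C)CCC=C(C)C | intermediate
5 | (4R)-2-(4-methoxyphenyl)-4-[(2S)-6-methylhept-5-en-2-yl]-1,3-dioxolane, epimers at the acetal carbon | COc1ccc(cc1)C1OC[C@H](O1)[C@@H](C)CCC=C(C)C | intermediate
6 | (2E,6S)-6-[(4R)-2-(4-methoxyphenyl)-1,3-dioxolan-4-yl]-2-methylhept-2-en-1-ol | COc1ccc(cc1)C1OC[C@H](O1)[C@@H](C)CC/C=C(\C)CO | intermediate
7 | [(2R,3R)-3-{(3S)-3-[(4R)-2-(4-methoxyphenyl)-1,3-dioxolan-4-yl]butyl}-2-methyloxiran-2-yl]methanol | COc1ccc(cc1)C1OC[C@H](O1)[C@@H](C)CC[C@H]2O[C@]2(C)CO | intermediate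
8 | (2S,6S)-6-[(4R)-2-(4-methoxyphenyl)-1,3-dioxolan-4-yl]-2-methylheptane-1,2-diol | COc1ccc(cc1)C1OC[C@H](O1)[C@@H](C)CCC[C@](C)(O)CO | intermediate
9 | (2S,6S)-6-[(4R)-2-(4-methoxyphenyl)-1,3-dioxolan-4-yl]-2-methyl-1,2-bis(triethylsilyloxy)heptane | COc1ccc(cc1)C1OC[C@H](O1)[C@@H](C)CCC[C@](C)(O[Si](CC)(CC)CC)CO[Si](CC)(CC)CC | intermediate
10 | dimethyl(alkoxy)sulfonium chloride of the primary oxygen of 9 (formed in the flask) | COc1ccc(cc1)C1OC[C@H](O1)[C@@H](C)CCC[C@](C)(O[Si](CC)(CC)CC)CO[S+](C)C.[Cl-] | intermediate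
11 | (2S,6S)-6-[(4R)-2-(4-methoxyphenyl)-1,3-dioxolan-4-yl]-2-methyl-2-(triethylsilyloxy)heptanal | COc1ccc(cc1)C1OC[C@H](O1)[C@@H](C)CCC[C@](C)(O[Si](CC)(CC)CC)C=O | intermediate
12 | (4R)-2-(4-methoxyphenyl)-4-[(2S,6S)-6-methyl-6-(triethylsilyloxy)oct-7-yn-2-yl]-1,3-dioxolane | COc1ccc(cc1)C1OC[C@H](O1)[C@@H](C)CCC[C@](C)(O[Si](CC)(CC)CC)C#C | intermediate
13 | (2R,3S,7S)-2-(4-methoxybenzyloxy)-3,7-dimethyl-7-(triethylsilyloxy)non-8-yn-1-ol | OC[C@H](OCc1ccc(OC)cc1)[C@@H](C)CCC[C@](C)(O[Si](CC)(CC)CC)C#C | intermediate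
14 | (2R,3S,7S)-2-(4-methoxybenzyloxy)-3,7-dimethyl-7-(triethylsilyloxy)non-8-ynal, east fragment | O=C[C@H](OCc1ccc(OC)cc1)[C@@H](C)CCC[C@](C)(O[Si](CC)(CC)CC)C#C | intermediate
15 | prenyl bromide | CC(C)=CCBr | starting material
16 | acetic acid | CC(=O)O | starting material
17 | dilithium acetate (enediolate, formed in the flask) | [Li+].[Li+].[CH2-]C(=O)[O-] | intermediate
18 | 5-methylhex-4-enoic acid | CC(C)=CCCC(=O)O | intermediate
19 | (R)-4-benzyl-2-oxazolidinone | O=C1N[C@H](Cc2ccccc2)CO1 | starting material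
20 | 5-methylhex-4-enoic pivalic anhydride (formed in the flask) | CC(C)=CCCC(=O)OC(=O)C(C)(C)C | intermediate
21 | (R)-4-benzyl-3-(5-methylhex-4-enoyl)oxazolidin-2-one | CC(C)=CCCC(=O)N1[C@H](Cc2ccccc2)COC1=O | intermediate
22 | (R)-4-benzyl-3-[(E)-6-hydroxy-5-methylhex-4-enoyl]oxazolidin-2-one | OC/C(C)=C/CCC(=O)N1[C@H](Cc2ccccc2)COC1=O | intermediate
23 | (R)-4-benzyl-3-[(E)-5-methyl-6-(triethylsilyloxy)hex-4-enoyl]oxazolidin-2-one, west fragment | CC[Si](CC)(CC)OC/C(C)=C/CCC(=O)N1[C@H](Cc2ccccc2)COC1=O | intermediate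
24 | Z dibutylboron enolate of 23 (formed in the flask) | CCCCB(CCCC)O/C(N1[C@H](Cc2ccccc2)COC1=O)=C\C/C=C(\C)CO[Si](CC)(CC)CC | intermediate
25 | O2-dibutylboron aldolate of 26 (formed in the flask) | O=C1OC[C@@H](Cc2ccccc2)N1C(=O)[C@H](C/C=C(\C)CO[Si](CC)(CC)CC)[C@@H](OB(CCCC)CCCC)[C@H](OCc3ccc(OC)cc3)[C@@H](C)CCC[C@](C)(O[Si](CC)(CC)CC)C#C | intermediate
26 | aldol adduct (1R,2R,3R,4S,8S): (4R)-4-benzyl-3-[(2R,3R,4R,5S,9S)-3-hydroxy-4-(4-methoxybenzyloxy)-5,9-dimethyl-2-[(2E)-3-methyl-4-(triethylsilyloxy)but-2-en-1-yl]-9-(triethylsilyloxy)undec-10-ynoyl]oxazolidin-2-one | O=C1OC[C@@H](Cc2ccccc2)N1C(=O)[C@H](C/C=C(\C)CO[Si](CC)(CC)CC)[C@@H](O)[C@H](OCc3ccc(OC)cc3)[C@@H](C)CCC[C@](C)(O[Si](CC)(CC)CC)C#C | intermediate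
27 | N-methoxy-N-methyl amide of the aldol acid (1R,2R,3R,4S,8S), C2–OH free | CON(C)C(=O)[C@H](C/C=C(\C)CO[Si](CC)(CC)CC)[C@@H](O)[C@H](OCc1ccc(OC)cc1)[C@@H](C)CCC[C@](C)(O[Si](CC)(CC)CC)C#C | intermediate
28 | O2-triethylsilyl ether of 27 | CON(C)C(=O)[C@H](C/C=C(\C)CO[Si](CC)(CC)CC)[C@@H](O[Si](CC)(CC)CC)[C@H](OCc1ccc(OC)cc1)[C@@H](C)CCC[C@](C)(O[Si](CC)(CC)CC)C#C | intermediate
29 | acyclic C15 methyl ketone (1R,2R,3R,4S,8S,12E), O2, O8, O11 silylated, O3 PMB, C9≡C10 | CC(=O)[C@H](C/C=C(\C)CO[Si](CC)(CC)CC)[C@@H](O[Si](CC)(CC)CC)[C@H](OCc1ccc(OC)cc1)[C@@H](C)CCC[C@](C)(O[Si](CC)(CC)CC)C#C | intermediate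
30 | C11 allylic alcohol of 29 | CC(=O)[C@H](C/C=C(\C)CO)[C@@H](O[Si](CC)(CC)CC)[C@H](OCc1ccc(OC)cc1)[C@@H](C)CCC[C@](C)(O[Si](CC)(CC)CC)C#C | intermediate
31 | (9E)-10-tributylstannyl alkene with C11–OH | CC(=O)[C@H](C/C=C(\C)CO)[C@@H](O[Si](CC)(CC)CC)[C@H](OCc1ccc(OC)cc1)[C@@H](C)CCC[C@](C)(O[Si](CC)(CC)CC)/C=C/[Sn](CCCC)(CCCC)CCCC | intermediate
32 | C11 methanesulfonate of 31 (formed in the flask) | CC(=O)[C@H](C/C=C(\C)COS(C)(=O)=O)[C@@H](O[Si](CC)(CC)CC)[C@H](OCc1ccc(OC)cc1)[C@@H](C)CCC[C@](C)(O[Si](CC)(CC)CC)/C=C/[Sn](CCCC)(CCCC)CCCC | intermediate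
33 | C11 allylic chloride with C10 vinylstannane | CC(=O)[C@H](C/C=C(\C)CCl)[C@@H](O[Si](CC)(CC)CC)[C@H](OCc1ccc(OC)cc1)[C@@H](C)CCC[C@](C)(O[Si](CC)(CC)CC)/C=C/[Sn](CCCC)(CCCC)CCCC | intermediate
34 | (1R,2R,3R,4S,8S,9E,12E)-1-acetyl-3-(4-methoxybenzyloxy)-4,8,12-trimethyl-2,8-bis(triethylsilyloxy)cyclotetradeca-9,12-diene (cembrane locants) | CC(=O)[C@H]1[C@@H](O[Si](CC)(CC)CC)[C@H](OCc2ccc(OC)cc2)[C@@H](C)CCC[C@](C)(O[Si](CC)(CC)CC)/C=C/C/C(C)=C/C1 | intermediate
35 | potassium C15/C17 enolate of 34 (formed in the flask) | [K+].C=C([O-])[C@H]1[C@@H](O[Si](CC)(CC)CC)[C@H](OCc2ccc(OC)cc2)[C@@H](C)CCC[C@](C)(O[Si](CC)(CC)CC)/C=C/C/C(C)=C/C1 | intermediate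
36 | C15 enol triflate, O2 and O8 silylated | C=C(OS(=O)(=O)C(F)(F)F)[C@H]1[C@@H](O[Si](CC)(CC)CC)[C@H](OCc2ccc(OC)cc2)[C@@H](C)CCC[C@](C)(O[Si](CC)(CC)CC)/C=C/C/C(C)=C/C1 | intermediate
37 | key precursor: C15 enol triflate with free C2 and C8 hydroxyls, O3 PMB (1R,2R,3R,4S,8S,9E,12E) | C=C(OS(=O)(=O)C(F)(F)F)[C@H]1[C@@H](O)[C@H](OCc2ccc(OC)cc2)[C@@H](C)CCC[C@](C)(O)/C=C/C/C(C)=C/C1 | intermediate
38 | carbon monoxide | [C-]#[O+] | starting material
39 | key product: (1S,2R,3R,4S,8S)-8-hydroxy-3-(4-methoxybenzyloxy)cembra-9E,12E,15(17)-trien-16,2-olide | C=C1C(=O)O[C@H]2[C@H](OCc3ccc(OC)cc3)[C@@H](C)CCC[C@](C)(O)/C=C/C/C(C)=C/C[C@@H]12 | intermediate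
40 | (1S,2R,3R,4S,8S)-3,8-dihydroxycembra-9E,12E,15(17)-trien-16,2-olide | C=C1C(=O)O[C@H]2[C@H](O)[C@@H](C)CCC[C@](C)(O)/C=C/C/C(C)=C/C[C@@H]12 | intermediate
41 | (1S,2R,3R,4S,8S)-3-acetoxy-8-hydroxycembra-9E,12E,15(17)-trien-16,2-olide | C=C1C(=O)O[C@H]2[C@H](OC(C)=O)[C@@H](C)CCC[C@](C)(O)/C=C/C/C(C)=C/C[C@@H]12 | intermediate
42 | CNP0202356.4, (1S,2R,3R,4S,8S,12R,13R)-3-acetoxy-12,13-epoxy-8-hydroxycembra-9E,15(17)-dien-16,2-olide | C=C1C(=O)O[C@H]2[C@H](OC(C)=O)[C@@H](C)CCC[C@](C)(O)/C=C/C[C@@]3(C)O[C@@H]3C[C@@H]12 | target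

**Step count and risk**

Total: 29 steps. Longest linear sequence: 25 steps (steps 1–11, then 16–29); the west branch (steps 12–15) joins at step 16.

Steps most likely to fail:

Step 23 (Stille macrocyclization). Intermolecular coupling and oligomerisation may outrun closure of the 14-membered ring, the stannane may be lost by protodestannylation, or the C12=C13 geometry may scramble through the π-allyl complex. The fallback closes the ring by olefin metathesis at C9=C10 and sets out from 30. Semi-hydrogenation of the terminal alkyne (H2, Pd/CaCO3 poisoned with Pb(OAc)2, quinoline) gives the vinyl carbinol F1. Treatment with MsCl, 2,4,6-collidine and LiCl gives, through the mesylate F2, the allylic chloride F3. Intermolecular Stille coupling of F3 with Bu3SnCH=CH2 (Pd2(dba)3, P(2-furyl)3, THF) gives the skipped triene F4. Ring-closing metathesis of F4 with the second-generation Grubbs catalyst at high dilution, with loss of ethene, should then give the E C9=C10 alkene and return to the route at 34.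

Step 26 (carbonylative lactonization). CO uptake may be slow on the hindered macrocyclic alkenylpalladium, so that reduction, elimination or hydrolysis of the triflate competes, or the catalyst may be deactivated. The fallback separates C–C bond formation from ring closure and sets out from 36. Palladium-catalysed methoxycarbonylation (Pd(OAc)2, 1,1'-bis(diphenylphosphino)ferrocene, CO, MeOH, Et3N, DMF) gives the methyl acrylate F5. HF·pyridine then frees the dihydroxy ester F6, and acid-catalysed lactonization (pyridinium p-toluenesulfonate, warm benzene) of the C2 hydroxyl onto the ester returns to the route at 39.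

Step 29 (Shi epoxidation). Oxygen transfer may also reach C9=C10, the catalyst may be mismatched with the face that the macrocycle exposes, or the acetate and methylene lactone may suffer at the basic pH. The fallback gives up catalyst control for substrate control: 41 is treated with m-chloroperbenzoic acid and NaHCO3 in CH2Cl2 at low temperature. The peracid should pick the most nucleophilic alkene (C12=C13) and attack from the outer face of the macrocycle. This leads directly from 41 to 42 without a new compound (F0).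

**Further compounds**

F1 | step 23 | vinyl carbinol: compound 30 with C9=C10H2 in place of the alkyne | CC(=O)[C@H](C/C=C(\C)CO)[C@@H](O[Si](CC)(CC)CC)[C@H](OCc1ccc(OC)cc1)[C@@H](C)CCC[C@](C)(O[Si](CC)(CC)CC)C=C
F2 | step 23 | C11 methanesulfonate of F1 | CC(=O)[C@H](C/C=C(\C)COS(C)(=O)=O)[C@@H](O[Si](CC)(CC)CC)[C@H](OCc1ccc(OC)cc1)[C@@H](C)CCC[C@](C)(O[Si](CC)(CC)CC)C=C
F3 | step 23 | C11 allylic chloride of F1 | CC(=O)[C@H](C/C=C(\C)CCl)[C@@H](O[Si](CC)(CC)CC)[C@H](OCc1ccc(OC)cc1)[C@@H](C)CCC[C@](C)(O[Si](CC)(CC)CC)C=C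
F4 | step 23 | skipped triene with C11-allyl terminus and C8 vinyl carbinol | CC(=O)[C@H](C/C=C(\C)CC=C)[C@@H](O[Si](CC)(CC)CC)[C@H](OCc1ccc(OC)cc1)[C@@H](C)CCC[C@](C)(O[Si](CC)(CC)CC)C=C
F5 | step 26 | macrocyclic methyl 2-substituted acrylate (C16 ester), O2 and O8 silylated | C=C(C(=O)OC)[C@H]1[C@@H](O[Si](CC)(CC)CC)[C@H](OCc2ccc(OC)cc2)[C@@H](C)CCC[C@](C)(O[Si](CC)(CC)CC)/C=C/C/C(C)=C/C1
F6 | step 26 | macrocyclic methyl acrylate with free C2 and C8 hydroxyls | C=C(C(=O)OC)[C@H]1[C@@H](O)[C@H](OCc2ccc(OC)cc2)[C@@H](C)CCC[C@](C)(O)/C=C/C/C(C)=C/C1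
F0 | step 29 | none | none
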